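in all of them: free monomer 23 mM; initiator 0.29 mol%
- west: protic impurity 9.7 mM; run made earlier
- south-west: protic impurity 15 mM; run made earlier
- Sunday's: protic impurity 6.90 mM; time 10 h
- Friday's: protic impurity 6.90 mM; time 40 h

| run | time / h | monomer in chains / % |
|---|---|---|
| west | 1.50 | 25 |
| west | 4.00 | 72 |
| west | 8.00 | 88 |
| west | 12.0 | 84 |
| south-west | 1.50 | 25 |
| south-west | 4.00 | 66 |
| south-west | 8.00 | 76 |
| south-west | 12.0 | 78 |

(readings scatter by 1.5 percentage points)

- the average divides the monomer in chains by the number of chains begun, living and dead together
- the earlier runs do not show the number of chains; that part of a forecast is a guess

* which of the two ends with the longer chains by the average number of monomer units in a chain (chains begun, living or dead) ("neither" if they lie within 10 %) (Sunday's / Friday's / neither)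
* average number of monomer units in a chain (chains begun, living or dead) at the end, Sunday's
* average number of monomer units in a chain (chains begun, living or dead) at the end, Friday's

The slowness of the west run was what I looked at first: its monomer in chains took 8.00 h to read 88 %, and at 12.0 h it read 84 %, so it had levelled off short of the charge. I supposed that the missing free monomer had gone to the protic impurity, one for one, in competition with growth.

The last two readings of each run then gave a reading of monomer lost per monomer in chains: 0.163 in the west run and 0.299 in the south-west run. Dividing the mean impurity present by these ratios gave the impurity level at which both ways take equal shares: 49.7 mM and 41.4 mM. The two readings differ, and I used their mean, 45.5 mM.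

For Sunday's flask, the charge over this level gave a first ratio of 0.152, hence a loss of 13.2 %. Putting that back lowered the mean impurity to 5.39 mM, and the second round gave the loss ratio 0.118, mean impurity over that level, the inverse of a selectivity factor. By this reckoning 89.4 % of the free monomer charged in Sunday's flask goes into chains.

Sunday's 10 h is later than the 8.00 h of the west run's levelling, so I expected the same share on Friday's and called the lengths equal. One number was not enough for a length, though: the readings do not show the chains begun.

The forecast said neither, with 307 units on Sunday's and 320 on Friday's, adding “I assume one per initiator”.

The two flasks gave neither, with 2070 units on Sunday's and 2070 on Friday's.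

    free monomer + living end → monomer in chains + living end, rate k1*[living end]*[free monomer] (k = 1200 M⁻¹ min⁻¹)
    free monomer + initiator → living end + monomer in chains (k = 0.0476 M⁻¹ min⁻¹)
    protic impurity + free monomer → quenched substrate (k = 0.135 M⁻¹ min⁻¹)

In Sunday's flask 85 % of the initiator charge still stood at 10.0 h. My loss ratio of 0.118 with Sunday's length means 0.00993 mM of chains begun.

For a neighbour, Sunday's flask with 17 mM of protic impurity, the same two rounds give a loss ratio of 0.305, so 76.6 % in chains. The computed neighbour holds 74.7 % of monomer in chains at 10.0 h, with chains of 1890 units on average.

The earlier runs and the new flask were generated by integration for an exercise, noise included.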